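**Retrosynthetic overview**

- Number the benzoate ring C1 (CO2Me), C2 (OH), C3 (prenyl), C4 (OH), C5 (prenyl), C6 (CH2CH2Ph). The unit C3–C4–C5 with its two prenyl groups is mirror-symmetric about C4 and is the skeleton of a symmetric ketone; C1, C2, C6 and the ester are the carbons of an alkylidenemalonate.
- The arene is taken back to a 4-carbomethoxycyclohexane-1,3-dione that lacks only the C1=C6 double bond. This is introduced last by selenenylation at C1, selenoxide syn-elimination and enolization.
- The dione, the only ring made in the route, comes from the lithium enolate of 2,10-dimethylundeca-2,9-dien-6-one and dimethyl 2-(3-phenylpropylidene)propanedioate by Michael addition (C5–C6) followed by Claisen closure (C2–C3).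
- The ketone comes from two successive prenylations of dimethyl 3-oxopentanedioate, one at each methylene, followed by hydrolysis and double decarboxylation. The alkylidenemalonate comes from a Knoevenagel condensation of 3-phenylpropanal with dimethyl malonate.

Key step: step 5

Remark on the chemistry: the target has no stereocentre. Compound 3 is therefore carried as the racemate and the sp3 centres in 4, 5 and 11 to 16 as mixtures of diastereomers; 12 and 14 are drawn as keto forms although they should exist largely as the C2–C3–C4 enol.

**Step 1**
Reactants: 1 dimethyl 3-oxopentanedioate; 2 1-bromo-3-methylbut-2-ene (prenyl bromide)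
Product: 3 dimethyl 2-(3-methylbut-2-enyl)-3-oxopentanedioate (racemic)
Conditions: 1 (1.2 equiv), NaH (1.0 equiv), THF, 0 °C; then 2 (1.0 equiv), 0 °C → rt
Reagents that add atoms: none
Why: Enolate C-alkylation (SN2 at the primary allylic carbon) of the sodium enolate of a β-keto diester, in which the base and the halide are the limiting reagents and the diester is in slight excess, so that a second alkylation should stay minor.

**Step 2**
Reactants: 3 dimethyl 2-(3-methylbut-2-enyl)-3-oxopentanedioate; 2 1-bromo-3-methylbut-2-ene (prenyl bromide)
Product: 4 dimethyl 2,4-bis(3-methylbut-2-enyl)-3-oxopentanedioate (mixture of meso and racemic forms)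
Conditions: NaH (1.05 equiv), THF, 0 °C; then 2 (1.05 equiv), 0 °C → rt
Reagents that add atoms: none
Why: Second enolate C-alkylation (SN2), in which deprotonation of 3 occurs at the still unsubstituted, more acidic and less hindered C4 methylene, so that the second prenyl group should enter at C4 and not at the already substituted C2.

**Step 3**
Reactants: 4 dimethyl 2,4-bis(3-methylbut-2-enyl)-3-oxopentanedioate
Product: 6 2,10-dimethylundeca-2,9-dien-6-one, via diacid 5 (not isolated)
Conditions: 2 M aq NaOH (2.5 equiv), MeOH, rt; then 1 M HCl to pH 3, 50 °C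
Reagents that add atoms: none
Why: Ester saponification followed by double decarboxylation of the bis-β-keto acid through the cyclic six-membered transition state (ketone cleavage of the acetoacetic ester type), under conditions mild enough to leave the trisubstituted alkenes untouched.

**Step 4**
Reactants: 7 3-phenylpropanal; 8 dimethyl malonate
Product: 9 dimethyl 2-(3-phenylpropylidene)propanedioate
Conditions: piperidine (0.1 equiv), AcOH (0.1 equiv), toluene, reflux, Dean–Stark trap
Reagents that add atoms: none
Why: Knoevenagel condensation by iminium activation of the aldehyde with piperidinium acetate, driven by azeotropic removal of water; the two identical ester groups leave no alkene geometry to control.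

**Step 5**
Reactants: 6 2,10-dimethylundeca-2,9-dien-6-one; 9 dimethyl 2-(3-phenylpropylidene)propanedioate
Product: 12 methyl 3,5-bis(3-methylbut-2-enyl)-2,4-dioxo-6-(2-phenylethyl)cyclohexane-1-carboxylate (mixture of diastereomers and enol forms), via lithium enolate 10 (not isolated), via Michael adduct 11 (not isolated)
Conditions: 6, LiN(iPr)2 (1.05 equiv), THF, −78 °C; 9, −78 → −40 °C; then NaOMe (1.5 equiv), MeOH, −40 °C → reflux; 1 M HCl, 0 °C
Reagents that add atoms: none
Why: The preformed lithium enolate 10 adds to the β-carbon of alkylidenemalonate 9 (Michael addition, bond C5–C6) to give the malonate enolate of 11, and in NaOMe/MeOH at reflux proton transfer provides a small equilibrium share of the α'-enolate, which attacks one malonate ester carbonyl and expels methoxide (intramolecular Claisen condensation, bond C2–C3). The closest known reaction type is the Michael–Claisen synthesis of cyclohexane-1,3-diones of the dimedone kind, where the same kind of δ-keto malonate closes in the same sense. The ring closes in a 6-(enolendo)-exo-trig mode, since both enolate carbons C3 and C4 lie inside the new ring while the attacked ester C=O is exocyclic to it. The four sp3 centres C1, C3, C5 and C6 form without control as an equilibrating mixture, which is harmless because all four become sp2 in the arene. The step needs 1,4-addition instead of γ-deprotonation of 9, which the preformed lithium enolate at −78 °C with no free amide base should secure, and it needs ring closure to win over retro-Michael cleavage, which is secured because methoxide converts the product at once into its stabilized 1,3-dione enolate and so drains all the preceding equilibria. Because ketone 6 is symmetric, neither the first enolization nor the α'-enolization offers a regiochemical choice.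

**Step 6**
Reactants: 12 methyl 3,5-bis(3-methylbut-2-enyl)-2,4-dioxo-6-(2-phenylethyl)cyclohexane-1-carboxylate
Product: 14 methyl 3,5-bis(3-methylbut-2-enyl)-2,4-dioxo-6-(2-phenylethyl)-1-(phenylselanyl)cyclohexane-1-carboxylate, via dilithium dianion 13 (not isolated)
Conditions: LiN(iPr)2 (2.2 equiv), THF–DMPU, −78 → 0 °C; PhSeCl (1.05 equiv), THF, −78 °C; aq NH4Cl
Reagents that add atoms: benzeneselenenyl chloride, Cl[Se]c1ccccc1
Why: The first equivalent of base removes the acidic 1,3-dione proton and the second removes H-1 between the ester and C2, so that the dianion should react with the selenium electrophile at its last-formed, most basic carbon C1 (α-selenenylation of an enolate, following the site selectivity of β-dicarbonyl dianions), with selenium entering trans to the C6 phenethyl group and thus cis to H-6.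

**Step 7**
Reactants: 14 methyl 3,5-bis(3-methylbut-2-enyl)-2,4-dioxo-6-(2-phenylethyl)-1-(phenylselanyl)cyclohexane-1-carboxylate
Product: 17 methyl 2,4-dihydroxy-3,5-bis(3-methylbut-2-enyl)-6-(2-phenylethyl)benzoate (the target), via selenoxide 15 (not isolated), via keto tautomer 16 (not isolated)
Conditions: mCPBA (1.0 equiv), CH2Cl2, −78 °C; then iPr2NH (3 equiv), −78 °C → rt
Reagents that add atoms: none
Why: Oxidation of the selenide at −78 °C is far faster than epoxidation of the prenyl alkenes, the selenoxide 15 undergoes syn-elimination with its only β-hydrogen H-6 to give ene-dione 16, and two enolizations then deliver the aromatic, hydrogen-bonded resorcylate, while the amine intercepts PhSeOH before it can add to the prenyl groups (selenoxide elimination followed by keto–enol tautomerization).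

**Compound list**

1 | dimethyl 3-oxopentanedioate | COC(=O)CC(=O)CC(=O)OC | starting material
2 | 1-bromo-3-methylbut-2-ene (prenyl bromide) | CC(C)=CCBr | starting material
3 | dimethyl 2-(3-methylbut-2-enyl)-3-oxopentanedioate (racemic) | COC(=O)CC(=O)C(CC=C(C)C)C(=O)OC | intermediate
4 | dimethyl 2,4-bis(3-methylbut-2-enyl)-3-oxopentanedioate (mixture of meso and racemic forms) | COC(=O)C(CC=C(C)C)C(=O)C(CC=C(C)C)C(=O)OC | intermediate
5 | 2,4-bis(3-methylbut-2-enyl)-3-oxopentanedioic acid (mixture of diastereomers) | OC(=O)C(CC=C(C)C)C(=O)C(CC=C(C)C)C(=O)O | intermediate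
6 | 2,10-dimethylundeca-2,9-dien-6-one | CC(C)=CCCC(=O)CCC=C(C)C | intermediate
7 | 3-phenylpropanal | O=CCCc1ccccc1 | starting material
8 | dimethyl malonate | COC(=O)CC(=O)OC | starting material
9 | dimethyl 2-(3-phenylpropylidene)propanedioate | COC(=O)C(=CCCc1ccccc1)C(=O)OC | intermediate
10 | lithium 2,10-dimethylundeca-2,5,9-trien-6-olate (enolate geometry not controlled) | CC(C)=CCC=C(O[Li])CCC=C(C)C | intermediate
11 | dimethyl 2-[9-methyl-4-(3-methylbut-2-enyl)-5-oxo-1-phenyldec-8-en-3-yl]propanedioate (mixture of diastereomers; present in the flask as its malonate enolate) | COC(=O)C(C(=O)OC)C(CCc1ccccc1)C(CC=C(C)C)C(=O)CCC=C(C)C | intermediate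
12 | methyl 3,5-bis(3-methylbut-2-enyl)-2,4-dioxo-6-(2-phenylethyl)cyclohexane-1-carboxylate (mixture of diastereomers and enol forms) | COC(=O)C1C(CCc2ccccc2)C(CC=C(C)C)C(=O)C(CC=C(C)C)C1=O | intermediate
13 | dilithium 4-(methoxycarbonyl)-2,6-bis(3-methylbut-2-enyl)-5-(2-phenylethyl)cyclohexa-1,3-diene-1,3-diolate (mixture of diastereomers) | COC(=O)C1=C(O[Li])C(CC=C(C)C)=C(O[Li])C(CC=C(C)C)C1CCc1ccccc1 | intermediate
14 | methyl 3,5-bis(3-methylbut-2-enyl)-2,4-dioxo-6-(2-phenylethyl)-1-(phenylselanyl)cyclohexane-1-carboxylate (mixture of diastereomers, selenium expected trans to the phenethyl group) | COC(=O)C1([Se]c2ccccc2)C(CCc2ccccc2)C(CC=C(C)C)C(=O)C(CC=C(C)C)C1=O | intermediate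
15 | methyl 3,5-bis(3-methylbut-2-enyl)-2,4-dioxo-6-(2-phenylethyl)-1-(phenylseleninyl)cyclohexane-1-carboxylate (mixture of diastereomers) | COC(=O)C1([Se](=O)c2ccccc2)C(CCc2ccccc2)C(CC=C(C)C)C(=O)C(CC=C(C)C)C1=O | intermediate
16 | methyl 3,5-bis(3-methylbut-2-enyl)-4,6-dioxo-2-(2-phenylethyl)cyclohex-1-ene-1-carboxylate (mixture of diastereomers) | COC(=O)C1=C(CCc2ccccc2)C(CC=C(C)C)C(=O)C(CC=C(C)C)C1=O | intermediate
17 | methyl 2,4-dihydroxy-3,5-bis(3-methylbut-2-enyl)-6-(2-phenylethyl)benzoate | COC(=O)c1c(O)c(CC=C(C)C)c(O)c(CC=C(C)C)c1CCc1ccccc1 | target

**Step count**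

Total steps: 7. Longest linear sequence: 6 steps (steps 1, 2, 3, 5, 6, 7); step 4 is a one-step side branch.

**Steps most likely to fail**

1. Step 5. The enolate may act as a base and deconjugate 9 by γ-deprotonation, or the Claisen closure at the substituted α'-carbon may be slow enough for retro-Michael cleavage and methanol addition to 9 to compete. The fallback reverses the polarity of the C6 carbon and sets out from ketone 6. A directed aldol addition of its lithium enolate to 3-phenylpropanal 7 (LiN(iPr)2, THF, −78 °C) should give the aldol 5-(1-hydroxy-3-phenylpropyl)-2,10-dimethylundeca-2,9-dien-6-one F1. MsCl/Et3N should convert this into the mesylate [9-methyl-4-(3-methylbut-2-enyl)-5-oxo-1-phenyldec-8-en-3-yl] methanesulfonate F2, and DBU should eliminate it to the enone (E)-2,10-dimethyl-5-(3-phenylpropylidene)undeca-2,9-dien-6-one F3. Michael addition of dimethyl malonate 8 to F3 under NaOMe in MeOH at reflux passes through the same adduct 11 and should close to dione 12, where the route is rejoined; no alkylidenemalonate is exposed to base in this variant.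

2. Step 6. Dianion formation may be incomplete, or selenium may be delivered to C3 of the dione or to a prenyl alkene instead of C1. The fallback avoids the dianion and sets out from dione 12. Double silylation (TMSOTf, Et3N, CH2Cl2, 0 °C) should give the diene methyl 3,5-bis(3-methylbut-2-enyl)-6-(2-phenylethyl)-2,4-bis(trimethylsilyloxy)cyclohexa-1,3-diene-1-carboxylate F4 (a regioisomeric bis-silyl diene would serve equally). Dehydrogenation of this cyclohexadiene with DDQ (1.0 equiv, CH2Cl2, 0 °C, short contact time) should give the arene methyl 3,5-bis(3-methylbut-2-enyl)-6-(2-phenylethyl)-2,4-bis(trimethylsilyloxy)benzoate F5. Mild desilylation (citric acid, aq MeOH) then returns to the route at target 17.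

3. Step 7. The selenoxide may lack a syn β-hydrogen if selenium entered cis to the phenethyl group, or electrophilic selenium by-products may add to the prenyl alkenes and cyclize the ortho-prenyl phenol. The fallback replaces the oxidative syn-elimination by a base-induced dehydrohalogenation and sets out from dione 12. The dianion 13, generated as in step 6, is quenched at −78 °C with BrCCl2CCl2Br to give the bromide methyl 1-bromo-3,5-bis(3-methylbut-2-enyl)-2,4-dioxo-6-(2-phenylethyl)cyclohexane-1-carboxylate F6. Treatment with Li2CO3 in DMF at 60 °C should eliminate HBr with no syn requirement and no oxidant, returning to the route at keto tautomer 16, which enolizes to 17.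

**Further compounds**

F1 | step 5 | 5-(1-hydroxy-3-phenylpropyl)-2,10-dimethylundeca-2,9-dien-6-one (mixture of diastereomers) | CC(C)=CCC(C(O)CCc1ccccc1)C(=O)CCC=C(C)C
F2 | step 5 | [9-methyl-4-(3-methylbut-2-enyl)-5-oxo-1-phenyldec-8-en-3-yl] methanesulfonate (mixture of diastereomers) | CC(C)=CCC(C(OS(C)(=O)=O)CCc1ccccc1)C(=O)CCC=C(C)C
F3 | step 5 | (E)-2,10-dimethyl-5-(3-phenylpropylidene)undeca-2,9-dien-6-one | CC(C)=CC/C(=C\CCc1ccccc1)C(=O)CCC=C(C)C
F4 | step 6 | methyl 3,5-bis(3-methylbut-2-enyl)-6-(2-phenylethyl)-2,4-bis(trimethylsilyloxy)cyclohexa-1,3-diene-1-carboxylate (mixture of diastereomers) | COC(=O)C1=C(O[Si](C)(C)C)C(CC=C(C)C)=C(O[Si](C)(C)C)C(CC=C(C)C)C1CCc1ccccc1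
F5 | step 6 | methyl 3,5-bis(3-methylbut-2-enyl)-6-(2-phenylethyl)-2,4-bis(trimethylsilyloxy)benzoate | COC(=O)c1c(O[Si](C)(C)C)c(CC=C(C)C)c(O[Si](C)(C)C)c(CC=C(C)C)c1CCc1ccccc1
F6 | step 7 | methyl 1-bromo-3,5-bis(3-methylbut-2-enyl)-2,4-dioxo-6-(2-phenylethyl)cyclohexane-1-carboxylate (mixture of diastereomers) | COC(=O)C1(Br)C(CCc2ccccc2)C(CC=C(C)C)C(=O)C(CC=C(C)C)C1=O
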